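**Retrosynthetic overview**

1. Ring C is closed last by making the aryl ketone bond C4–C4a (flavanone numbering; ring A = phloroglucinol ring, ring B = catechol ring, ring C = pyranone). An enzymatic intramolecular Friedel–Crafts acylation (C-acyltransferase) of a fully unprotected thioester releases the natural product itself.
2. Feature that allows it: C4a is the only carbon of ring A that bears hydrogen (C6 and C8 carry the prenyl groups). It lies ortho to the ether oxygen O1 and to the free 5-OH and para to the 7-OH, and the tether O1–C2–C3 holds the thioester carbon C4 in reach for a six-membered closure.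
3. Before that, O1–C2 is cut: Mitsunobu inversion of an (R)-β-hydroxy ester by symmetric 2,4-diprenylphloroglucinol, so that C2 is fixed in an open chain and never sits in a flavanone under base.
4. The carbinol comes from asymmetric transfer hydrogenation of a β-keto ester (Roskamp homologation of 3,4-diacetoxybenzaldehyde). Ring A comes from methyl 2,4,6-trihydroxybenzoate by double C-prenylation and decarboxylation.
5. Order of rings: rings A and B are bought as arenes and only decorated; ring C is the one ring that is formed, in the last step.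

Key step: step 8

Assumption: the drawn stereocentre is C2 with S configuration, and a variant of the bacterial C-acyltransferase that accepts the tethered substrate is taken to be obtainable by directed evolution.

**Route**

Step 1
Reactants: 1 methyl 2,4,6-trihydroxybenzoate
Product: 2 methyl 2,4,6-trihydroxy-3,5-bis(3-methylbut-2-en-1-yl)benzoate
Conditions: prenyl bromide (2.2 equiv), KOH (10% aq.), 0 °C, N2
Reagents that add atoms: prenyl bromide (1-bromo-3-methylbut-2-ene), CC(C)=CCBr
Why: C-alkylation of the ambident phloroglucinol phenoxide, favoured in water because hydrogen bonding shields the oxygens, should place one prenyl group on each of the two free ring carbons while the ester blocks the third (phenoxide C-prenylation as used for acylphloroglucinols).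

Step 2
Reactants: 2 methyl 2,4,6-trihydroxy-3,5-bis(3-methylbut-2-en-1-yl)benzoate
Product: 4 2,4-bis(3-methylbut-2-en-1-yl)benzene-1,3,5-triol (2,4-diprenylphloroglucinol), via diprenyl trihydroxybenzoic acid 3 (not isolated)
Conditions: KOH (2 M aq.), reflux, N2; then 1 M HCl to pH 4, 40 °C
Reagents that add atoms: none
Why: Saponification followed by protodecarboxylation of the 2,4,6-trihydroxybenzoic acid, which should lose CO2 readily through C-protonation of the electron-rich ring (ester hydrolysis, then decarboxylation of a phloroglucinol carboxylic acid).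

Step 3
Reactants: 5 3,4-diacetoxybenzaldehyde
Product: 6 ethyl 3-(3,4-diacetoxyphenyl)-3-oxopropanoate
Conditions: ethyl diazoacetate (1.3 equiv), NbCl5 (5 mol %), CH2Cl2, rt
Reagents that add atoms: ethyl diazoacetate, CCOC(=O)C=[N+]=[N-]
Why: Roskamp reaction: Lewis acid-promoted addition of the diazo ester to the aldehyde and 1,2-hydride shift with loss of N2 should give the β-keto ester without touching the aryl acetates.

Step 4
Reactants: 6 ethyl 3-(3,4-diacetoxyphenyl)-3-oxopropanoate
Product: 7 ethyl (R)-3-(3,4-diacetoxyphenyl)-3-hydroxypropanoate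
Conditions: RuCl[(R,R)-TsDPEN](p-cymene) (1 mol %), HCO2H/Et3N (5:2), 30 °C
Reagents that add atoms: none
Why: Noyori asymmetric transfer hydrogenation: the (R,R) catalyst should deliver hydride to the ketone face fixed by the CH–π contact between the aryl group and the p-cymene ligand, as for simple aryl alkyl ketones, which sets the carbinol carbon (the future C2) as R.

Step 5
Reactants: 4 2,4-diprenylphloroglucinol; 7 ethyl (R)-3-(3,4-diacetoxyphenyl)-3-hydroxypropanoate
Product: 8 ethyl (S)-3-(3,4-diacetoxyphenyl)-3-[3,5-dihydroxy-2,4-bis(3-methylbut-2-en-1-yl)phenoxy]propanoate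
Conditions: PPh3, DIAD, toluene/THF, 0 °C to rt (4 in 2.5-fold excess, excess recovered)
Reagents that add atoms: none
Why: Mitsunobu reaction: SN2 attack of a phenolic oxygen on the activated benzylic carbinol should invert it to S (the final C2 configuration), the electron-poor diacetoxyphenyl group disfavouring ionization; of the three hydroxyls of 4 only the two equivalent ones with a single ortho prenyl group should react, and the excess of 4 holds back double etherification.

Step 6
Reactants: 8 ethyl (S)-3-(3,4-diacetoxyphenyl)-3-[3,5-dihydroxy-2,4-bis(3-methylbut-2-en-1-yl)phenoxy]propanoate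
Product: 9 (S)-3-(3,4-dihydroxyphenyl)-3-[3,5-dihydroxy-2,4-bis(3-methylbut-2-en-1-yl)phenoxy]propanoic acid
Conditions: LiOH·H2O (6 equiv), THF/MeOH/H2O (degassed), 0 °C to rt, Ar; then 1 M HCl to pH 3
Reagents that add atoms: lithium hydroxide, [Li+].[OH-]
Why: Saponification of the ethyl ester and of both aryl acetates by hydroxide; the carboxylate formed does not enolize, so the β-aryloxy stereocentre should stay S.

Step 7
Reactants: 9 (S)-3-(3,4-dihydroxyphenyl)-3-[3,5-dihydroxy-2,4-bis(3-methylbut-2-en-1-yl)phenoxy]propanoic acid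
Product: 11 S-(2-acetamidoethyl) (S)-3-(3,4-dihydroxyphenyl)-3-[3,5-dihydroxy-2,4-bis(3-methylbut-2-en-1-yl)phenoxy]propanethioate, via N-hydroxysuccinimide ester 10 (not isolated)
Conditions: N-hydroxysuccinimide, EDC·HCl, THF, 0 °C; then N-acetylcysteamine (3 equiv), THF/potassium phosphate buffer (KH2PO4/K2HPO4, pH 7.5), rt
Reagents that add atoms: N-acetylcysteamine, CC(=O)NCCS
Why: Carbodiimide activation to the N-hydroxysuccinimide ester and thiolysis by the far more nucleophilic thiol should give the thioester in the presence of the four free phenols (active ester route to N-acetylcysteamine thioesters of phenolic acids).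

Step 8
Reactants: 11 S-(2-acetamidoethyl) (S)-3-(3,4-dihydroxyphenyl)-3-[3,5-dihydroxy-2,4-bis(3-methylbut-2-en-1-yl)phenoxy]propanethioate
Product: 13 (2S)-2-(3,4-dihydroxyphenyl)-5,7-dihydroxy-6,8-bis(3-methylbut-2-en-1-yl)chroman-4-one (6,8-diprenyleriodictyol), via acyl-enzyme thioester 12 (not isolated)
Conditions: C-acyltransferase PhlA/PhlB/PhlC of Pseudomonas protegens (evolved variant, cell-free extract), potassium phosphate buffer (KH2PO4/K2HPO4, 50 mM, pH 7.5), DMSO (20% v/v), sodium L-ascorbate, N2, 30 °C
Reagents that add atoms: none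
Why: Proposed new method: the cofactor-free C-acyltransferase should take the acyl group of 11 onto its active-site cysteine (acyl-enzyme 12, with loss of N-acetylcysteamine) and pass it to carbon of the bound phloroglucinol phenolate, here the tethered ring A, so that C4a attacks the thioester carbonyl and the resulting dienone re-aromatizes to the hydrogen-bonded 5-hydroxy aryl ketone; the closest known reaction type is the intermolecular biocatalytic Friedel–Crafts C-acylation (and Fries-type acyl shift) of resorcinols and phloroglucinols by this enzyme class with thioester or phenyl ester donors, which has not been shown intramolecularly or on an acceptor of this size, so an evolved variant is needed. Ring C closes by a 6-exo-trig acyl substitution through the tether O1–C2–C3. No stereocentre is formed, and C2 should stay S because neutral buffer allows neither ionization of the benzylic ether nor retro-oxa-Michael opening. The step needs C- over O-acylation in the presence of four free phenols, which is the native chemoselectivity of the enzyme, and a single ring position, which the substrate secures: C4a is the only ring A carbon that bears hydrogen, and it stands ortho to one hydroxyl (5-OH) and para to another (7-OH), as the acceptor carbon of this enzyme class must. The two prenyl groups, which any acid strong enough to C-acylate an unprotected polyphenol would cyclize onto the neighbouring hydroxyls, should not be touched at pH 7.5.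

**Compound list**

1 | methyl 2,4,6-trihydroxybenzoate | COC(=O)c1c(O)cc(O)cc1O | starting material
2 | methyl 2,4,6-trihydroxy-3,5-bis(3-methylbut-2-en-1-yl)benzoate | COC(=O)c1c(O)c(CC=C(C)C)c(O)c(CC=C(C)C)c1O | intermediate
3 | 2,4,6-trihydroxy-3,5-bis(3-methylbut-2-en-1-yl)benzoic acid | OC(=O)c1c(O)c(CC=C(C)C)c(O)c(CC=C(C)C)c1O | intermediate (not isolated)
4 | 2,4-bis(3-methylbut-2-en-1-yl)benzene-1,3,5-triol (2,4-diprenylphloroglucinol) | CC(C)=CCc1c(O)cc(O)c(CC=C(C)C)c1O | intermediate
5 | 3,4-diacetoxybenzaldehyde | CC(=O)Oc1ccc(C=O)cc1OC(C)=O | starting material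
6 | ethyl 3-(3,4-diacetoxyphenyl)-3-oxopropanoate | CCOC(=O)CC(=O)c1ccc(OC(C)=O)c(OC(C)=O)c1 | intermediate
7 | ethyl (R)-3-(3,4-diacetoxyphenyl)-3-hydroxypropanoate | CCOC(=O)C[C@@H](O)c1ccc(OC(C)=O)c(OC(C)=O)c1 | intermediate
8 | ethyl (S)-3-(3,4-diacetoxyphenyl)-3-[3,5-dihydroxy-2,4-bis(3-methylbut-2-en-1-yl)phenoxy]propanoate | CC(C)=CCc1c(O)c(CC=C(C)C)c(O[C@@H](CC(=O)OCC)c2ccc(OC(C)=O)c(OC(C)=O)c2)cc1O | intermediate
9 | (S)-3-(3,4-dihydroxyphenyl)-3-[3,5-dihydroxy-2,4-bis(3-methylbut-2-en-1-yl)phenoxy]propanoic acid | CC(C)=CCc1c(O)c(CC=C(C)C)c(O[C@@H](CC(=O)O)c2ccc(O)c(O)c2)cc1O | intermediate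
10 | 2,5-dioxopyrrolidin-1-yl (S)-3-(3,4-dihydroxyphenyl)-3-[3,5-dihydroxy-2,4-bis(3-methylbut-2-en-1-yl)phenoxy]propanoate (N-hydroxysuccinimide ester of 9) | CC(C)=CCc1c(O)c(CC=C(C)C)c(O[C@@H](CC(=O)ON2C(=O)CCC2=O)c2ccc(O)c(O)c2)cc1O | intermediate (not isolated)
11 | S-(2-acetamidoethyl) (S)-3-(3,4-dihydroxyphenyl)-3-[3,5-dihydroxy-2,4-bis(3-methylbut-2-en-1-yl)phenoxy]propanethioate | CC(C)=CCc1c(O)c(CC=C(C)C)c(O[C@@H](CC(=O)SCCNC(C)=O)c2ccc(O)c(O)c2)cc1O | intermediate
12 | acyl-enzyme thioester: the acyl group of 11 on the sulfur of the active-site cysteine (the cysteine residue is drawn as its N-acetyl N'-methylamide) | CC(=O)N[C@@H](CSC(=O)C[C@H](Oc1cc(O)c(CC=C(C)C)c(O)c1CC=C(C)C)c1ccc(O)c(O)c1)C(=O)NC | intermediate (not isolated)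
13 | (2S)-2-(3,4-dihydroxyphenyl)-5,7-dihydroxy-6,8-bis(3-methylbut-2-en-1-yl)chroman-4-one (6,8-diprenyleriodictyol) | CC(C)=CCc1c(O)c(CC=C(C)C)c2c(c1O)C(=O)C[C@@H](c1ccc(O)c(O)c1)O2 | target

**Summary**

Total step count: 8
Longest linear sequence: 6 steps (steps 3, 4, 5, 6, 7, 8)

Steps most likely to fail:

1. Step 8 (proposed new method). The tethered, doubly prenylated thioester may not be taken up by the acyltransferase (no transfer of the acyl group to the active-site cysteine, or no productive folding of ring A onto the acyl-enzyme), so that slow hydrolysis of the thioester in the buffer takes over. The fallback is a protecting-group-based chemical Friedel–Crafts closure; it sets out from acid 9 and comes back to the route at 13. Exhaustive silylation of 9 (TBSOTf, 2,6-lutidine, CH2Cl2) should give the tert-butyldimethylsilyl ester tetrakis(silyl ether) F1. Aqueous acetic acid in THF should cleave only the silyl ester to the tetrakis(tert-butyldimethylsilyl) ether acid F2. Trifluoroacetic anhydride (CH2Cl2, 0 °C) should convert F2 into the mixed trifluoroacetic anhydride F3, which acylates C4a in an intramolecular Friedel–Crafts reaction to the tetrakis(silyl) flavanone F4; no free hydroxyl lies next to a prenyl group at this stage, so acid-induced chroman formation is not possible. Et3N·3HF in THF should then remove the four silyl groups and give 13.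

2. Step 5. E2 elimination of the activated β-hydroxy ester to the cinnamate, double etherification of the triol and partial loss of configuration by ionization may compete. The fallback replaces the Mitsunobu reaction by the SN2 opening of a β-lactone (it also stands in for steps 3, 4 and 6); it sets out from phenol 4 and comes back to the route at acid 9. Commercial 3,4-dihydroxybenzaldehyde is mesylated (MsCl, Et3N, CH2Cl2) to 3,4-bis(methylsulfonyloxy)benzaldehyde F5. A cinchona alkaloid-catalysed acetyl chloride–aldehyde cyclocondensation (AcCl, iPr2NEt, LiClO4, CH2Cl2/Et2O, −78 °C) with whichever of the pseudoenantiomeric catalysts O-trimethylsilylquinine or O-trimethylsilylquinidine leads to the R series should give (R)-4-[3,4-bis(methylsulfonyloxy)phenyl]oxetan-2-one F6. The potassium phenoxide of 4 (K2CO3, DMF, 0 °C, excess 4) should open the lactone by SN2 attack at the benzylic carbon with inversion; elimination cannot occur in this ring and the sulfonates are inert to phenoxide. Acidification gives (S)-3-[3,4-bis(methylsulfonyloxy)phenyl]-3-[3,5-dihydroxy-2,4-bis(3-methylbut-2-en-1-yl)phenoxy]propanoic acid F7. NaOH (aq.)/MeOH at 60 °C under argon should then cleave both aryl mesylates and give 9.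

3. Step 1. Over-alkylation (geminal or triple prenylation with loss of aromaticity) and O-alkylation may leave little of the 3,5-diprenyl product. The fallback uses two ortho-Claisen rearrangements from the 4-hydroxyl in place of direct C-alkylation; it sets out from 1 and comes back to the route at 2. O-Alkylation of the most acidic, non-chelated 4-hydroxyl under zerovalent palladium catalysis (tert-butyl 2-methylbut-3-en-2-yl carbonate, Pd(PPh3)4, THF) should give methyl 2,6-dihydroxy-4-(2-methylbut-3-en-2-yloxy)benzoate F8. Aromatic Claisen rearrangement (toluene, 110 °C) should move the group to the ortho carbon as a prenyl group and give methyl 2,4,6-trihydroxy-3-(3-methylbut-2-en-1-yl)benzoate F9. Repeating the O-alkylation should give methyl 2,6-dihydroxy-4-(2-methylbut-3-en-2-yloxy)-3-(3-methylbut-2-en-1-yl)benzoate F10, whose Claisen rearrangement can only go to the remaining ortho carbon and gives 2.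

**Further compounds**

F1 | step 8 | tert-butyldimethylsilyl (S)-3-[3,4-bis(tert-butyldimethylsilyloxy)phenyl]-3-[3,5-bis(tert-butyldimethylsilyloxy)-2,4-bis(3-methylbut-2-en-1-yl)phenoxy]propanoate | CC(C)=CCc1c(O[Si](C)(C)C(C)(C)C)c(CC=C(C)C)c(O[C@@H](CC(=O)O[Si](C)(C)C(C)(C)C)c2ccc(O[Si](C)(C)C(C)(C)C)c(O[Si](C)(C)C(C)(C)C)c2)cc1O[Si](C)(C)C(C)(C)C
F2 | step 8 | (S)-3-[3,4-bis(tert-butyldimethylsilyloxy)phenyl]-3-[3,5-bis(tert-butyldimethylsilyloxy)-2,4-bis(3-methylbut-2-en-1-yl)phenoxy]propanoic acid | CC(C)=CCc1c(O[Si](C)(C)C(C)(C)C)c(CC=C(C)C)c(O[C@@H](CC(=O)O)c2ccc(O[Si](C)(C)C(C)(C)C)c(O[Si](C)(C)C(C)(C)C)c2)cc1O[Si](C)(C)C(C)(C)C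
F3 | step 8 | mixed anhydride of F2 with trifluoroacetic acid | CC(C)=CCc1c(O[Si](C)(C)C(C)(C)C)c(CC=C(C)C)c(O[C@@H](CC(=O)OC(=O)C(F)(F)F)c2ccc(O[Si](C)(C)C(C)(C)C)c(O[Si](C)(C)C(C)(C)C)c2)cc1O[Si](C)(C)C(C)(C)C
F4 | step 8 | (2S)-5,7-bis(tert-butyldimethylsilyloxy)-2-[3,4-bis(tert-butyldimethylsilyloxy)phenyl]-6,8-bis(3-methylbut-2-en-1-yl)chroman-4-one | CC(C)=CCc1c(O[Si](C)(C)C(C)(C)C)c(CC=C(C)C)c2c(c1O[Si](C)(C)C(C)(C)C)C(=O)C[C@@H](c1ccc(O[Si](C)(C)C(C)(C)C)c(O[Si](C)(C)C(C)(C)C)c1)O2
F5 | step 5 | 3,4-bis(methylsulfonyloxy)benzaldehyde | CS(=O)(=O)Oc1ccc(C=O)cc1OS(C)(=O)=O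
F6 | step 5 | (R)-4-[3,4-bis(methylsulfonyloxy)phenyl]oxetan-2-one | O=C1C[C@H](c2ccc(OS(C)(=O)=O)c(OS(C)(=O)=O)c2)O1
F7 | step 5 | (S)-3-[3,4-bis(methylsulfonyloxy)phenyl]-3-[3,5-dihydroxy-2,4-bis(3-methylbut-2-en-1-yl)phenoxy]propanoic acid | CC(C)=CCc1c(O)c(CC=C(C)C)c(O[C@@H](CC(=O)O)c2ccc(OS(C)(=O)=O)c(OS(C)(=O)=O)c2)cc1O
F8 | step 1 | methyl 2,6-dihydroxy-4-(2-methylbut-3-en-2-yloxy)benzoate | COC(=O)c1c(O)cc(OC(C)(C)C=C)cc1O
F9 | step 1 | methyl 2,4,6-trihydroxy-3-(3-methylbut-2-en-1-yl)benzoate | COC(=O)c1c(O)cc(O)c(CC=C(C)C)c1O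
F10 | step 1 | methyl 2,6-dihydroxy-4-(2-methylbut-3-en-2-yloxy)-3-(3-methylbut-2-en-1-yl)benzoate | COC(=O)c1c(O)cc(OC(C)(C)C=C)c(CC=C(C)C)c1O
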